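**Retrosynthetic overview**
1. Numbering: ring B (2,4-dihydroxy-3-methoxyphenyl)–C1H2–C2H2–C3(=O)–C4H2–C5H2–C6H2–C7H2–ring A (4-methoxyphenyl). The C3 ketone has an ethylene unit on each side (C1–C2 and C4–C5), so C1–C5 is a latent penta-1,4-dien-3-one, a C5 bis-acceptor.
2. Key disconnections: ring B C1'–C1 and C5–C6, the two β-carbons of divinyl ketone. Three components (2-methoxyresorcinol, divinyl ketone, a 4-methoxyphenethyl nucleophile) are joined in one flask.
3. Ring B is 2-methoxyresorcinol itself. It is (time-averaged) C2v-symmetric, and its equivalent C4–H and C6–H are each ortho to one OH and para to the other, so it enters unprotected as a C–H nucleophile with one possible site.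
4. The two vinyl groups are told apart by the reaction itself. The carbanion addition leaves a 2-silyloxy-1,3-diene that is no acceptor, and acid then re-arms the second vinyl ketone for the arene.
5. Rings: none is kept. The only ring formed is a transient 2-methoxychroman (C2'–O to C3). It closes after the ring B–C1 bond and is reopened in the same flask.

Key step: step 3

Remark on the chemistry: the SMILES holds no stereocentre and no stereogenic double bond, so the target is achiral. The demand for a single enantiomer is met by the compound as such, and no asymmetric step is planned.

**Route**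

Step 1
Reactants: 1 1,5-dichloropentan-3-one
Product: 2 penta-1,4-dien-3-one (divinyl ketone), kept cold as a dried, assayed Et2O solution
Conditions: Et3N (2.1 equiv), BHT (cat.), Et2O, 0 °C to rt; filter, cold dilute aq. NaHSO4 wash, MgSO4; use the same day
Reagents that add atoms: none
Why: Double E1cB dehydrochlorination of a β,β'-dichloro ketone with a tertiary amine is the standard entry to vinyl ketones, the ammonium salt is filtered off, and low temperature, dilution and the radical inhibitor hold back polymerisation.

Step 2
Reactants: 3 1-(2-bromoethyl)-4-methoxybenzene (4-methoxyphenethyl bromide)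
Product: 4 [2-(4-methoxyphenyl)ethyl]magnesium bromide, titrated THF solution
Conditions: Mg turnings (1.5 equiv), 1,2-dibromoethane (cat.), THF, 30–40 °C, slow addition
Reagents that add atoms: magnesium, [Mg]
Why: Grignard reagent formation by insertion of magnesium into a primary alkyl bromide, in which slow addition at high dilution limits Wurtz coupling and the aryl methyl ether is inert.

Step 3
Reactants: 2 penta-1,4-dien-3-one; 4 [2-(4-methoxyphenyl)ethyl]magnesium bromide; 5 2-methoxybenzene-1,3-diol (2-methoxyresorcinol)
Product: 9 1-(2,4-dihydroxy-3-methoxyphenyl)-7-(4-methoxyphenyl)heptan-3-one (target), via silyl dienol ether 6 (not isolated), via vinyl ketone 7 (not isolated), via mixed ketal 8 (not isolated)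
Conditions: i) 2 (1.0 equiv), Me3SiCl (2.5 equiv), CuI·2LiCl (10 mol %), THF–Et2O, –78 °C, Ar, 4 (1.1 equiv) added slowly; ii) 5 (3 equiv) in MeOH, –78 °C to 40 °C; iii) 1 M aq. HCl, rt
Reagents that add atoms: chlorotrimethylsilane, C[Si](C)(C)Cl (Me3Si group, held only in 6); methanol, CO (MeO group, held only in 8); water, O (ketone oxygen of 9, delivered in the ketal hydrolysis)
Why: Divinyl ketone 2 serves as a C5 bis-acceptor: a silyl-chloride-accelerated, copper-catalysed (Kharasch-type) 1,4-addition of Grignard reagent 4 forms C5–C6 and is trapped as the 2-silyloxy-1,3-diene 6, whose remaining vinyl group is no longer an acceptor, so mono-addition is secured by the product itself and a slight excess of 4 can consume all of 2. Methanol converts the surplus Me3SiCl into HCl, which protonates 6 at C4, the only carbon activated by the silyloxy group, and so re-arms the second acceptor as vinyl ketone 7 only once 5 is present. The protonated enone is then attacked by the arene in an acid-catalysed Friedel–Crafts-type Michael alkylation, the reaction type long used to join phenols and hydroquinones to methyl vinyl ketone in acidic methanol, and this forms the ring B–C1 bond. Site selectivity rests on the substrate: in 5 the positions C4–H and C6–H are symmetry-equivalent and each is ortho to one OH and para to the other, C5–H is meta to both, reversible O-addition drains back under acid, and the excess of 5 holds down a second alkylation of the product ring. The OH ortho to the new chain closes on the C3 carbonyl (6-exo-trig, then exchange of OH for OMe through the oxocarbenium ion) to the mixed ketal 8, whose single stereocentre forms without control as a racemate and is erased when aqueous acid reopens the ring to 9. The target itself has no stereocentre, and no phenol protecting group is needed at any point.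

Atom origin in 9: C1–C5 come from 2, C6–C7 and ring A from 4, and ring B with its three oxygens from 5.

**Compound list**
1 | 1,5-dichloropentan-3-one | ClCCC(=O)CCCl | starting material
2 | penta-1,4-dien-3-one (divinyl ketone) | C=CC(=O)C=C | intermediate
3 | 1-(2-bromoethyl)-4-methoxybenzene | COc1ccc(CCBr)cc1 | starting material
4 | [2-(4-methoxyphenyl)ethyl]magnesium bromide | COc1ccc(CC[Mg]Br)cc1 | intermediate
5 | 2-methoxybenzene-1,3-diol (2-methoxyresorcinol) | COc1c(O)cccc1O | starting material
6 | {[(3Z)-7-(4-methoxyphenyl)hepta-1,3-dien-3-yl]oxy}trimethylsilane (drawn Z, geometry without consequence) | C=C/C(O[Si](C)(C)C)=C/CCCc1ccc(OC)cc1 | intermediate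
7 | 7-(4-methoxyphenyl)hept-1-en-3-one | C=CC(=O)CCCCc1ccc(OC)cc1 | intermediate
8 | rac-2,8-dimethoxy-2-[4-(4-methoxyphenyl)butyl]-3,4-dihydro-2H-chromen-7-ol | COc1ccc(CCCCC2(OC)CCc3ccc(O)c(OC)c3O2)cc1 | intermediate
9 | 1-(2,4-dihydroxy-3-methoxyphenyl)-7-(4-methoxyphenyl)heptan-3-one | COc1ccc(CCCCC(=O)CCc2ccc(O)c(OC)c2O)cc1 | target

Total step count: 3
Longest linear sequence: 2 (step 1 or step 2, then step 3)

**Steps most likely to fail**

1. Step 3 (key step).
- In stage i, slow silyl trapping may let the magnesium dienolate add to unreacted 2 and start oligomerisation. The silyloxydiene may also enter a cycloaddition with 2 if the mixture warms before the quench.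
- In the acid stage, reversible capture of the enone by chloride or methanol may stall the arene addition. The product ring may be alkylated a second time, or the oxocarbenium ion may be captured by a second arene.
- Fallback: the ketone is built at C3–C4 by acyl substitution instead of two conjugate additions. It sets out from 5 and comes back at 9.
- Compound 5 is condensed with acrylic acid over a sulfonic acid resin in refluxing toluene (hydroarylation and lactonisation, with site selectivity again fixed by symmetry). This gives 7-hydroxy-8-methoxy-3,4-dihydro-2H-chromen-2-one F1.
- The lactone is opened with N,O-dimethylhydroxylamine hydrochloride and iPrMgCl in THF to 3-(2,4-dihydroxy-3-methoxyphenyl)-N-methoxy-N-methylpropanamide F2.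
- Commercial 1-(4-bromobutyl)-4-methoxybenzene is turned with magnesium into [4-(4-methoxyphenyl)butyl]magnesium bromide F3. An excess of it, of which two equivalents are spent on the phenols, converts F2 into 9 in a Weinreb ketone synthesis.

2. Step 1.
- The dienone may polymerise by radical or amine-initiated pathways while it is generated, washed or stored. Material may also be lost through its volatility and water solubility.
- Fallback: the C5 linchpin is given up, and the enone is assembled as C2 + C3 + C2. It sets out from 4 and comes back at 7.
- Copper-catalysed 1,4-addition of 4 to acrolein in the presence of Me3SiCl (THF, –78 °C) gives trimethyl{[(1E)-5-(4-methoxyphenyl)pent-1-en-1-yl]oxy}silane F4.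
- Aqueous acid at work-up cleaves it to 5-(4-methoxyphenyl)pentanal F5.
- Vinylmagnesium bromide adds to the aldehyde to give rac-7-(4-methoxyphenyl)hept-1-en-3-ol F6.
- Oxidation with activated MnO2 in CH2Cl2 gives 7, which is combined with 5 under stages ii and iii of step 3.

3. Step 2.
- Wurtz-type homocoupling and β-elimination during the magnesium insertion may give a low and irreproducible titre.
- Fallback: a reductive cross-electrophile coupling replaces the preformed organometal. It sets out from 3 (together with 2) and comes back at 7.
- A nickel-catalysed reductive conjugate addition of bromide 3 to 2 (NiCl2·dme with a phenanthroline-type ligand, Mn powder, Et3SiCl, DMF) should give triethyl{[(3Z)-7-(4-methoxyphenyl)hepta-1,3-dien-3-yl]oxy}silane F7. This keeps the same built-in stop after one addition.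
- Methanolic HCl in the presence of 5 releases 7 from F7 and carries it on as in stages ii and iii of step 3.

**Further compounds**
F1 | step 3 | 7-hydroxy-8-methoxy-3,4-dihydro-2H-chromen-2-one | COc1c(O)ccc2c1OC(=O)CC2
F2 | step 3 | 3-(2,4-dihydroxy-3-methoxyphenyl)-N-methoxy-N-methylpropanamide | CON(C)C(=O)CCc1ccc(O)c(OC)c1O
F3 | step 3 | [4-(4-methoxyphenyl)butyl]magnesium bromide | COc1ccc(CCCC[Mg]Br)cc1
F4 | step 1 | trimethyl{[(1E)-5-(4-methoxyphenyl)pent-1-en-1-yl]oxy}silane | C[Si](C)(C)O/C=C/CCCc1ccc(OC)cc1
F5 | step 1 | 5-(4-methoxyphenyl)pentanal | COc1ccc(CCCCC=O)cc1
F6 | step 1 | rac-7-(4-methoxyphenyl)hept-1-en-3-ol | C=CC(O)CCCCc1ccc(OC)cc1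
F7 | step 2 | triethyl{[(3Z)-7-(4-methoxyphenyl)hepta-1,3-dien-3-yl]oxy}silane | C=C/C(O[Si](CC)(CC)CC)=C/CCCc1ccc(OC)cc1
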